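**Assumptions (one line):** Stereodescriptors are read from the SMILES: THP 2R,3R,4S,6S; chain C3′ S; benzylic C7 R; both alkenes E. The catalyst and enzyme hands named below are taken to be available or found by screening. MOM = CH2OCH3, TES = SiEt3, TBS = SiMe2tBu.

## Retrosynthetic overview
1. The target is released from the polyprotected ketone **39**, which comes from ring-A aryllithium **38** and THP Weinreb amide **28**. The chain diarylmethine C7 is set by a chiral-BINOL o-quinone-methide alkenylation of benzhydrol **35** with alkenylboronic acid **9**.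
2. The THP is the only ring formed. It is closed last by intramolecular SN2 etherification (C2 alkoxide on C6 mesylate, inversion at C6) to give the 2,6-trans ring.
3. Its acyclic precursor **24** comes from an E-enolate Ireland–Claisen of ester **23**. This sets C3/C4 and the E-styryl group.
4. Ester **23** joins KRED-derived (R)-β-silyloxy acid **22** (C2) to lipase-resolved (S)-allylic alcohol unit **16** (C7, which is transferred to C4). Unit **16** is made by cross-metathesis of **11** and **15**.
5. Both carbinols (C3′ and C6) come from one hydrolytic-kinetic-resolution epoxide, used in both hands. All p-hydroxyphenyl groups are carried as MOM ethers.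

## Route

**Step 1**
Reactants: 1 methyl 3-(4-hydroxyphenyl)propanoate
Product: 2 methyl 3-[4-(MOMO)phenyl]propanoate
Conditions: MOMCl, iPr2NEt, CH2Cl2, 0 °C→rt
Reagents that add atoms: chloromethyl methyl ether, ClCOC
Why: Phenol is masked as a MOM acetal that survives the organometallic, basic and Ru steps; no stereocenter is involved.

**Step 2**
Reactants: 2
Product: 3 3-[4-(MOMO)phenyl]propanal
Conditions: DIBAL-H (1.1 equiv), CH2Cl2, –78 °C
Reagents that add atoms: none
Why: Partial ester reduction stops at the aldehyde through a stable aluminate hemiacetal.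

**Step 3**
Reactants: 3
Product: 4 rac-2-{2-[4-(MOMO)phenyl]ethyl}oxirane
Conditions: Me3S⁺I⁻, n-BuLi, THF, –10→0 °C
Reagents that add atoms: trimethylsulfonium iodide, C[S+](C)C.[I-] (supplies CH2)
Why: Corey–Chaykovsky methylene transfer gives the terminal epoxide as a racemate from achiral materials.

**Step 4**
Reactants: 4
Product: 5 (S)-2-{2-[4-(MOMO)phenyl]ethyl}oxirane
Conditions: (S,S)-(salen)Co(III)OAc (0.5 mol%), H2O (0.55 equiv), THF, 0 °C→rt
Reagents that add atoms: none (water ends up in the diol by-product)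
Why: Jacobsen hydrolytic kinetic resolution; the chiral Co catalyst sets the first stereocenter (C3′ precursor) and leaves the (S)-epoxide. The (R,R) complex is used if the opposite sense is seen.

**Step 5**
Reactants: 4
Product: 6 (R)-2-{2-[4-(MOMO)phenyl]ethyl}oxirane
Conditions: (R,R)-(salen)Co(III)OAc (0.5 mol%), H2O (0.55 equiv), THF, 0 °C→rt
Reagents that add atoms: none
Why: The same resolution with the opposite catalyst hand gives the (R)-epoxide, the C6 precursor that is inverted later.

**Step 6**
Reactants: 5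
Product: 7 (S)-1-[4-(MOMO)phenyl]hex-5-yn-3-ol
Conditions: lithium acetylide–ethylenediamine, DMSO, 15 °C→rt
Reagents that add atoms: lithium acetylide, [Li+].[C-]#C (supplies C2H)
Why: SN2 opening at the unhindered terminal CH2 leaves the carbinol stereocenter untouched, so (S) is retained.

**Step 7**
Reactants: 7
Product: 8 (S)-TBS ether of 7
Conditions: TBSCl, imidazole, DMF, rt
Reagents that add atoms: TBSCl, C[Si](C)(Cl)C(C)(C)C
Why: Silylation protects C3′–OH and does not touch the stereocenter.

**Step 8**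
Reactants: 8
Product: 9 (E)-alkenylboronic acid, (S)-C3′
Conditions: catecholborane, neat, 70 °C; then H2O, THF, rt
Reagents that add atoms: catecholborane, B1Oc2ccccc2O1 (supplies B); water, O (supplies the B–OH groups)
Why: Syn-hydroboration of the terminal alkyne places boron on the terminal carbon and fixes the E-alkene.

**Step 9**
Reactants: 6
Product: 10 (R)-1-[4-(MOMO)phenyl]hex-5-en-3-ol
Conditions: CH2=CHMgBr, CuI (10 mol%), THF, –40 °C
Reagents that add atoms: vinylmagnesium bromide, C=C[Mg]Br (supplies vinyl)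
Why: Cuprate opening at the terminal epoxide carbon gives the homoallylic alcohol with the (R) carbinol retained.

**Step 10**
Reactants: 10
Product: 11 (R)-TES ether of 10
Conditions: TESCl, imidazole, DMF, rt
Reagents that add atoms: chlorotriethylsilane, CC[Si](Cl)(CC)CC
Why: TES is chosen as the protecting group that can later be removed selectively in the presence of TBS.

**Step 11**
Reactants: 12 4-hydroxybenzaldehyde
Product: 13 4-(MOMO)benzaldehyde
Conditions: MOMCl, iPr2NEt, CH2Cl2, 0 °C→rt
Reagents that add atoms: ClCOC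
Why: Phenol protection.

**Step 12**
Reactants: 13
Product: 14 rac-1-[4-(MOMO)phenyl]prop-2-en-1-ol
Conditions: CH2=CHMgBr, THF, 0 °C
Reagents that add atoms: C=C[Mg]Br (supplies vinyl)
Why: 1,2-Addition to the aldehyde gives the racemic allylic alcohol.

**Step 13**
Reactants: 14
Product: 15 (S)-1-[4-(MOMO)phenyl]prop-2-en-1-ol
Conditions: Candida antarctica lipase B (a lipase, EC 3.1.1.3; Novozym 435), vinyl acetate, MTBE, 25 °C, stop at ~50% conversion
Reagents that add atoms: none (the acetate goes to the (R)-ester by-product)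
Why: Enzymatic kinetic resolution: the lipase acylates the (R)-carbinol, leaving the (S)-alcohol that later transfers chirality to C4.

**Step 14**
Reactants: 11 and 15
Product: 16 (3R,5E,7S)-1,7-bis[4-(MOMO)phenyl]-3-(TESO)hept-5-en-7-ol
Conditions: Hoveyda–Grubbs II (5 mol%), 1,4-benzoquinone (10 mol%), CH2Cl2, 40 °C
Reagents that add atoms: none (ethylene is lost)
Why: Cross-metathesis of the two terminal alkenes is thermodynamically E-selective and leaves both carbinol stereocenters untouched.

**Step 15**
Reactants: 17 4-hydroxyacetophenone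
Product: 18 4-(MOMO)acetophenone
Conditions: MOMCl, iPr2NEt, CH2Cl2, 0 °C→rt
Reagents that add atoms: ClCOC
Why: Phenol protection.

**Step 16**
Reactants: 18
Product: 19 ethyl 3-[4-(MOMO)phenyl]-3-oxopropanoate
Conditions: NaH, diethyl carbonate, toluene, reflux
Reagents that add atoms: diethyl carbonate, CCOC(=O)OCC (supplies CO2Et)
Why: Claisen-type acylation of the methyl ketone enolate gives the β-ketoester.

**Step 17**
Reactants: 19
Product: 20 ethyl (R)-3-hydroxy-3-[4-(MOMO)phenyl]propanoate
Conditions: (R)-selective ketoreductase (an alcohol-dehydrogenase-type oxidoreductase, EC 1.1.1.–), NADP⁺, glucose/GDH recycling, KPi pH 7, 10% DMSO, 30 °C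
Reagents that add atoms: none (the hydride from NADPH adds hydrogen only)
Why: Enzymatic asymmetric ketone reduction sets C2 (R) by face-selective hydride delivery in the active site.

**Step 18**
Reactants: 20
Product: 21 ethyl (R)-3-(TBSO)-3-[4-(MOMO)phenyl]propanoate
Conditions: TBSCl, imidazole, DMF, rt
Reagents that add atoms: TBSCl, C[Si](C)(Cl)C(C)(C)C
Why: The silyl ether keeps the C2 oxygen inert during enolization and is cleaved later by fluoride.

**Step 19**
Reactants: 21
Product: 22 (R)-3-(TBSO)-3-[4-(MOMO)phenyl]propanoic acid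
Conditions: LiOH·H2O, THF/H2O, 0 °C→rt
Reagents that add atoms: water, O (supplies the acid OH)
Why: Saponification under mild conditions avoids β-elimination of the silyloxy group.

**Step 20**
Reactants: 22 and 16
Product: 23 allylic ester of 22 with (S)-alcohol 16
Conditions: EDC·HCl, DMAP (0.1 equiv), CH2Cl2, 0 °C→rt
Reagents that add atoms: none
Why: Steglich esterification proceeds at the O–H bond, so the allylic stereocenter is untouched.

**Step 21**
Reactants: 23
Product: 24 (3R,4S)-acid of the Claisen product (2R,3R,4S acyclic; C6 still (R)-OTES)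
Conditions: LDA, THF (no HMPA), –78 °C; TMSCl, –78→25 °C, 12 h; aqueous NaH2PO4 workup
Reagents that add atoms: none (TMSCl is lost; the workup hydrolyses the silyl ester)
Why: Ireland–Claisen [3,3] through the E-enolate-derived ketene acetal and a chair TS with the aryl group equatorial. The (S)-carbinol fixes the alkene face (C4 = S), the acetal geometry gives the anti relationship (C3 = R), and the E-styryl group is formed.

**Step 22**
Reactants: 24
Product: 25 Weinreb amide of 24
Conditions: MeNHOMe·HCl, EDC·HCl, HOBt, iPr2NEt, CH2Cl2, 0 °C→rt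
Reagents that add atoms: N,O-dimethylhydroxylamine hydrochloride, CONC.Cl (supplies N(OMe)Me)
Why: The non-epimerising amide coupling gives an acyl donor that stops at the ketone stage with aryllithiums.

**Step 23**
Reactants: 25
Product: 26 C6 alcohol (TES removed)
Conditions: PPTS (0.2 equiv), MeOH/CH2Cl2, 0 °C→rt
Reagents that add atoms: none
Why: The labile TES ether is cleaved selectively, leaving the benzylic TBS ether, the MOM ethers and the amide.

**Step 24**
Reactants: 26
Product: 27 C6 mesylate (R)
Conditions: MsCl, Et3N, CH2Cl2, –10 °C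
Reagents that add atoms: methanesulfonyl chloride, CS(=O)(=O)Cl
Why: Sulfonylation converts the (R)-alcohol, with retention, into a leaving group for inversion.

**Step 25**
Reactants: 27
Product: 28 THP Weinreb amide (2R,3R,4S,6S)
Conditions: TBAF (3 equiv), THF, 0→35 °C
Reagents that add atoms: none
Why: Fluoride unmasks the C2 alkoxide, which closes the ring by intramolecular Williamson 6-exo SN2 at C6. Inversion turns C6 (R) into (S) and retains C2 (R), giving the 2,6-trans THP.

**Step 26**
Reactants: 29 3,5-dihydroxyanisole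
Product: 30 1,3-bis(MOMO)-5-methoxybenzene
Conditions: MOMCl (2.5 equiv), iPr2NEt, CH2Cl2, 0 °C→rt
Reagents that add atoms: ClCOC
Why: Two MOM groups both protect the phenols and serve as cooperative ortho-directing groups.

**Step 27**
Reactants: 30
Product: 31 2,6-bis(MOMO)-4-methoxybenzaldehyde
Conditions: n-BuLi, THF, 0 °C; then DMF, –78 °C→rt
Reagents that add atoms: N,N-dimethylformamide, CN(C)C=O (supplies CHO)
Why: Directed ortho-metalation between the two MOMO groups places the formyl group at C2 of the resorcinol ring, flanked by the two future phenols.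

**Step 28**
Reactants: 31
Product: 32 2-hydroxy-4-methoxy-6-(MOMO)benzaldehyde
Conditions: MgBr2·OEt2 (1.1 equiv), CH2Cl2, 0 °C→rt
Reagents that add atoms: none
Why: Carbonyl-chelation-directed cleavage of one ortho MOM group stops at the H-bonded salicylaldehyde, which is deactivated to further chelation.

**Step 29**
Reactants: 33 4-bromophenol
Product: 34 1-bromo-4-(MOMO)benzene
Conditions: MOMCl, iPr2NEt, CH2Cl2, 0 °C→rt
Reagents that add atoms: ClCOC
Why: Protected aryl source for the Grignard reagent.

**Step 30**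
Reactants: 32 and 34
Product: 35 rac-[2-hydroxy-4-methoxy-6-(MOMO)phenyl][4-(MOMO)phenyl]methanol
Conditions: 34, Mg, THF, reflux (ArMgBr, 2.3 equiv); then 32, 0 °C; NH4Cl; used directly
Reagents that add atoms: none (Mg is not retained)
Why: Grignard 1,2-addition to the salicylaldehyde (phenoxide formed first) gives the o-hydroxybenzhydrol, which is the o-QM precursor; the carbinol carbon is racemic and is destroyed in the next step.

**Step 31**
Reactants: 35 and 9
Product: 36 (R)-diarylmethine [(R)-C7] with E-alkenyl chain and free ortho-OH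
Conditions: (S)-3,3′-Br2-BINOL (20 mol%), toluene, 4 Å MS, 50 °C, 24 h
Reagents that add atoms: none (the alkenyl group comes from 9)
Why: The BINOL-boronate generates the planar o-quinone methide and delivers the E-alkenyl group enantioselectively in a conjugate alkenylation. This sets C7 (R) with retention of the E-alkene, and the catalyst hand is screened to give (R).

**Step 32**
Reactants: 36
Product: 37 ring-A bis-MOM ether of 36
Conditions: MOMCl, iPr2NEt, CH2Cl2, 0 °C→rt
Reagents that add atoms: ClCOC
Why: Capping the free phenol prevents it from quenching the aryllithium later.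

**Step 33**
Reactants: 37
Product: 38 aryl bromide (Br between OMe and OMOM on ring A)
Conditions: NBS (1.05 equiv), MeCN, –20 °C, dark
Reagents that add atoms: N-bromosuccinimide, O=C1CCC(=O)N1Br (supplies Br)
Why: Electrophilic bromination of the trioxygenated ring goes to the only activated position (C4 and C6 are equivalent), while the E-alkene and the C7–H are not touched without radical initiation.

**Step 34**
Reactants: 38 and 28
Product: 39 protected target (aryl ketone)
Conditions: t-BuLi (2 equiv), THF, –78 °C, 10 min; then 28, –78→–20 °C; NH4Cl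
Reagents that add atoms: none
Why: Br/Li exchange gives the hindered aryllithium, which adds to the Weinreb amide. The stable chelated tetrahedral intermediate collapses to the ketone only on quench, so the ketone is never exposed to base and C3 is not epimerised.

**Step 35**
Reactants: 39
Product: 40 C3′ alcohol (TBS removed)
Conditions: HF·pyridine, THF/pyridine, 0→25 °C, 24 h
Reagents that add atoms: none
Why: Mild, non-basic fluoride removes the secondary TBS ether without epimerising C3 α to the ketone.

**Step 36**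
Reactants: 40
Product: 41 Blepharocalyxin B
Conditions: ZnBr2 (10 equiv), n-PrSH (20 equiv), CH2Cl2, 0 °C→rt
Reagents that add atoms: none
Why: Lewis-acid thiolysis cleaves all seven MOM acetals under near-neutral conditions that leave the alkenes, the ketone and the strained THP stereocenters intact.

## Compound list
1 | methyl 3-(4-hydroxyphenyl)propanoate | COC(=O)CCc1ccc(O)cc1 | starting material
2 | methyl 3-[4-(MOMO)phenyl]propanoate | COC(=O)CCc1ccc(OCOC)cc1 | intermediate
3 | 3-[4-(MOMO)phenyl]propanal | O=CCCc1ccc(OCOC)cc1 | intermediate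
4 | rac-2-{2-[4-(MOMO)phenyl]ethyl}oxirane | C1OC1CCc1ccc(OCOC)cc1 | intermediate
5 | (S)-epoxide | C1O[C@H]1CCc1ccc(OCOC)cc1 | intermediate
6 | (R)-epoxide | C1O[C@@H]1CCc1ccc(OCOC)cc1 | intermediate
7 | (S)-1-[4-(MOMO)phenyl]hex-5-yn-3-ol | C#CC[C@@H](O)CCc1ccc(OCOC)cc1 | intermediate
8 | (S)-TBS ether of 7 | C#CC[C@@H](O[Si](C)(C)C(C)(C)C)CCc1ccc(OCOC)cc1 | intermediate
9 | (E)-alkenylboronic acid, (S)-OTBS | OB(O)/C=C/C[C@@H](O[Si](C)(C)C(C)(C)C)CCc1ccc(OCOC)cc1 | intermediate
10 | (R)-1-[4-(MOMO)phenyl]hex-5-en-3-ol | C=CC[C@H](O)CCc1ccc(OCOC)cc1 | intermediate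
11 | (R)-TES ether of 10 | C=CC[C@H](O[Si](CC)(CC)CC)CCc1ccc(OCOC)cc1 | intermediate
12 | 4-hydroxybenzaldehyde | O=Cc1ccc(O)cc1 | starting material
13 | 4-(MOMO)benzaldehyde | O=Cc1ccc(OCOC)cc1 | intermediate
14 | rac-1-[4-(MOMO)phenyl]prop-2-en-1-ol | C=CC(O)c1ccc(OCOC)cc1 | intermediate
15 | (S)-1-[4-(MOMO)phenyl]prop-2-en-1-ol | C=C[C@H](O)c1ccc(OCOC)cc1 | intermediate
16 | (3R,5E,7S)-1,7-bis[4-(MOMO)phenyl]-3-(TESO)hept-5-en-7-ol | O[C@@H](/C=C/C[C@H](O[Si](CC)(CC)CC)CCc1ccc(OCOC)cc1)c1ccc(OCOC)cc1 | intermediate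
17 | 4-hydroxyacetophenone | CC(=O)c1ccc(O)cc1 | starting material
18 | 4-(MOMO)acetophenone | CC(=O)c1ccc(OCOC)cc1 | intermediate
19 | ethyl 3-[4-(MOMO)phenyl]-3-oxopropanoate | CCOC(=O)CC(=O)c1ccc(OCOC)cc1 | intermediate
20 | ethyl (R)-3-hydroxy-3-[4-(MOMO)phenyl]propanoate | CCOC(=O)C[C@@H](O)c1ccc(OCOC)cc1 | intermediate
21 | ethyl (R)-3-(TBSO)-3-[4-(MOMO)phenyl]propanoate | CCOC(=O)C[C@@H](O[Si](C)(C)C(C)(C)C)c1ccc(OCOC)cc1 | intermediate
22 | (R)-3-(TBSO)-3-[4-(MOMO)phenyl]propanoic acid | OC(=O)C[C@@H](O[Si](C)(C)C(C)(C)C)c1ccc(OCOC)cc1 | intermediate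
23 | allylic ester from 22 and 16 | O=C(C[C@@H](O[Si](C)(C)C(C)(C)C)c1ccc(OCOC)cc1)O[C@@H](/C=C/C[C@H](O[Si](CC)(CC)CC)CCc1ccc(OCOC)cc1)c1ccc(OCOC)cc1 | intermediate
24 | Claisen acid (acyclic 2R,3R,4S; C6 (R)-OTES) | OC(=O)[C@@H]([C@@H](O[Si](C)(C)C(C)(C)C)c1ccc(OCOC)cc1)[C@H](/C=C/c1ccc(OCOC)cc1)C[C@@H](CCc1ccc(OCOC)cc1)O[Si](CC)(CC)CC | intermediate
25 | Weinreb amide of 24 | CON(C)C(=O)[C@@H]([C@@H](O[Si](C)(C)C(C)(C)C)c1ccc(OCOC)cc1)[C@H](/C=C/c1ccc(OCOC)cc1)C[C@@H](CCc1ccc(OCOC)cc1)O[Si](CC)(CC)CC | intermediate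
26 | C6 alcohol | CON(C)C(=O)[C@@H]([C@@H](O[Si](C)(C)C(C)(C)C)c1ccc(OCOC)cc1)[C@H](/C=C/c1ccc(OCOC)cc1)C[C@@H](CCc1ccc(OCOC)cc1)O | intermediate
27 | C6 mesylate | CON(C)C(=O)[C@@H]([C@@H](O[Si](C)(C)C(C)(C)C)c1ccc(OCOC)cc1)[C@H](/C=C/c1ccc(OCOC)cc1)C[C@@H](CCc1ccc(OCOC)cc1)OS(C)(=O)=O | intermediate
28 | THP Weinreb amide (2R,3R,4S,6S) | CON(C)C(=O)[C@@H]1[C@H](/C=C/c2ccc(OCOC)cc2)C[C@H](CCc2ccc(OCOC)cc2)O[C@H]1c1ccc(OCOC)cc1 | intermediate
29 | 3,5-dihydroxyanisole | COc1cc(O)cc(O)c1 | starting material
30 | 1,3-bis(MOMO)-5-methoxybenzene | COc1cc(OCOC)cc(OCOC)c1 | intermediate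
31 | 2,6-bis(MOMO)-4-methoxybenzaldehyde | COc1cc(OCOC)c(C=O)c(OCOC)c1 | intermediate
32 | 2-hydroxy-4-methoxy-6-(MOMO)benzaldehyde | COc1cc(O)c(C=O)c(OCOC)c1 | intermediate
33 | 4-bromophenol | Oc1ccc(Br)cc1 | starting material
34 | 1-bromo-4-(MOMO)benzene | COCOc1ccc(Br)cc1 | intermediate
35 | rac-o-hydroxybenzhydrol | COc1cc(O)c(C(O)c2ccc(OCOC)cc2)c(OCOC)c1 | intermediate
36 | (R)-diarylmethine, free ortho-OH | COc1cc(O)c([C@H](/C=C/C[C@@H](O[Si](C)(C)C(C)(C)C)CCc2ccc(OCOC)cc2)c2ccc(OCOC)cc2)c(OCOC)c1 | intermediate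
37 | ring-A bis-MOM ether | COc1cc(OCOC)c([C@H](/C=C/C[C@@H](O[Si](C)(C)C(C)(C)C)CCc2ccc(OCOC)cc2)c2ccc(OCOC)cc2)c(OCOC)c1 | intermediate
38 | aryl bromide | COc1cc(OCOC)c([C@H](/C=C/C[C@@H](O[Si](C)(C)C(C)(C)C)CCc2ccc(OCOC)cc2)c2ccc(OCOC)cc2)c(OCOC)c1Br | intermediate
39 | fully protected target | COc1cc(OCOC)c([C@H](/C=C/C[C@@H](O[Si](C)(C)C(C)(C)C)CCc2ccc(OCOC)cc2)c2ccc(OCOC)cc2)c(OCOC)c1C(=O)[C@@H]1[C@H](/C=C/c2ccc(OCOC)cc2)C[C@H](CCc2ccc(OCOC)cc2)O[C@H]1c1ccc(OCOC)cc1 | intermediate
40 | C3′-OH, MOM-protected | COc1cc(OCOC)c([C@H](/C=C/C[C@@H](O)CCc2ccc(OCOC)cc2)c2ccc(OCOC)cc2)c(OCOC)c1C(=O)[C@@H]1[C@H](/C=C/c2ccc(OCOC)cc2)C[C@H](CCc2ccc(OCOC)cc2)O[C@H]1c1ccc(OCOC)cc1 | intermediate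
41 | Blepharocalyxin B | COc1cc(O)c([C@H](/C=C/C[C@@H](O)CCc2ccc(O)cc2)c2ccc(O)cc2)c(O)c1C(=O)[C@@H]1[C@H](/C=C/c2ccc(O)cc2)C[C@H](CCc2ccc(O)cc2)O[C@H]1c1ccc(O)cc1 | target

## Totals
Total steps: 36 (several run in parallel branches). Longest linear sequence: 16 steps (1, 2, 3, 5, 9, 10, 14, 20, 21, 22, 23, 24, 25, 34, 35, 36).

## Three steps most likely to fail
1. **Step 25, SN2 closure to the strained 2,6-trans THP (axial aryl and acyl).** Elimination of the mesylate or C3 epimerisation under fluoride could compete.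
   *Fallback:* use a different ring construction. Run a Jacobsen Cr(III)-catalysed hetero-Diels–Alder of Danishefsky's diene with aldehyde **13** to give the 2-aryl-dihydropyranone. Then add the 2-(4-MOMO-phenyl)ethyl cuprate conjugately for 2,6-trans-THP-4-one, and build C3/C4 on that ring.
2. **Step 31, o-QM alkenylation.** The ee may be low on this hindered, doubly ortho-oxygenated o-QM.
   *Fallback:* change the bond construction. Make the (R)-3,3-diarylpropene by an Ir-catalysed asymmetric allylic arylation of a 4-MOMO-cinnamyl carbonate with bis-MOM ring A, then attach the chain by cross-metathesis with homoallylic silyl ether **11**-type (S)-partner.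
3. **Step 34, hindered ArLi addition / C3 epimerisation / C7 deprotonation.**
   *Fallback:* change the connection order. Reduce Weinreb amide **28** to the aldehyde with DIBAL at –78 °C, add the less hindered ArLi by 1,2-addition at –78 °C, and oxidise the carbinol with Dess–Martin periodinane/NaHCO3.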